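(The runs stem from a simulated flask from invented constants; the scatter is artificial.)

Two questions are put to you on the red flask, and both ask where its nucleophile goes.

| setting | red | green | flask |
|---|---|---|---|
| solid electrophile | 33 mM | 50 mM | 33 mM |
| nucleophile | 36.3 mM | 36.3 mM | 36.3 mM |
| free base | 16.5 mM | 16.5 mM | 16.5 mM |
| remark | the very flask that is asked about, followed so far | run made earlier |  |
| time |  |  | 10 d |

- red (time / d: solid electrophile / %, product / %): 0.250: 89, 5; 0.833: 76, 13; 1.25: 75, 19; 2.00: 71, 17; 3.00: 65, 21
- green (time / d: solid electrophile / %, product / %): 0.625: 83, 6; 1.04: 78, 6; 2.08: 79, 11; 4.00: 78, 16; 8.00: 73, 18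

(readings scatter by 2 percentage points)

1. part of the solid electrophile that has reacted (what has only dissolved counts as not reacted) at 10 d
2. share of free nucleophile in free nucleophile and protonated nucleophile together, at 10 d

- solid, in amounts per volume of the solution: solid electrophile
- the analysis behind the earlier runs scatters by 2 percentage points, standard deviation
- steps that have been proposed: solid electrophile <-> electrophile; electrophile + nucleophile -> acid set free + product; acid set free -> by-product carried off; nucleophile + acid set free <-> protonated nucleophile; acid set free + free base <-> salt of the base; nucleophile <-> dormant form
- at the start none of the solid electrophile is in solution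
- what has only dissolved of solid electrophile counts as not reacted
- the earlier runs do not show how much of nucleophile is bound; that part of a forecast is a guess

At an even charge, a percent of solid electrophile and a percent of nucleophile are the same thing, so take that as the zero of the scale: red stands at 1.10 nucleophile per solid electrophile and green at 0.726, with equal nucleophile charges. Keep the books on nucleophile, then. Green's last reading, at 8.00 d, opens the product entry with 24.8%, and this is the nucleophile yield, product as a fraction of the nucleophile charged. Red's yield at 3.00 d is 19.1%, more than green's 15.2% at 2.08 d and less than green's 22.0% at 4.00 d, so as far as these readings show, the runs share one curve on this scale. The remaining 75.2% of green's nucleophile stays one unsplit entry, free, protonated or dormant, because the runs do not divide it. My reckoning carries green's yield to red: 27.3% reacted at 8.00 d, a little more by 10 d, and any free share is a guess.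

The forecast gives 30%, more than my figure, and 80% free, holding that “most should sit on the base”.

The flask gives 29.3% reacted and a free share of 14.4%.

    solid electrophile ⇌ electrophile, rate k1*(cs1 - [electrophile]) while solid is left; crystals form when [electrophile] > cs1 (solubility = 4.20 mM, k = 0.00360 min⁻¹)
    electrophile + nucleophile → acid set free + product (k = 0.0920 L mol⁻¹ min⁻¹)
    acid set free → by-product carried off (k = 0.00150 min⁻¹)
    nucleophile + acid set free ⇌ protonated nucleophile, settled at all times (K = 23000 L mol⁻¹)
    acid set free + free base ⇌ salt of the base (K = 87.0 L mol⁻¹, k = 0.190 L mol⁻¹ min⁻¹)
    nucleophile ⇌ dormant form (K = 27.0, k = 8.40 × 10⁻⁴ min⁻¹)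

The red flask's nucleophile is charged at more than its solid electrophile, so by charge the solid electrophile is the limiting reagent, and at 10 d the books on nucleophile close at 26.6% product, 60.6% dormant, 10.9% protonated and 1.84% free, while salt of the base, on the same scale, stands at 1.01%, less than the protonated nucleophile. That yield stands beside the 24.8% carried from green. Put on the neighbour flask with 22 mM of nucleophile, 0.667 equiv to the solid, it reckons 17.8% reacted, and that flask gives 19.2%.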